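Each mole of left-handed product or right-handed product has, we take it, used one mole of partner, so the product peaks let us keep partner's books.

| flask | left-handed substrate | right-handed substrate | partner | remark | time |
|---|---|---|---|---|---|
| north | 0.25 M | 0.25 M | 1 M | run made earlier |  |
| north-east | 1 M | 1 M | 1 M | run made earlier |  |
| flask | 0.50 M | 0.50 M | 1.00 M |  | 30 h |

| run | time / h | left-handed product / % | right-handed product / % |
|---|---|---|---|
| north | 2.50 | 12.5 | 4.8 |
| north | 8.00 | 23.8 | 10.9 |
| north | 12.0 | 28.8 | 13.4 |
| north | 20.0 | 35.3 | 17.6 |
| north | 30.0 | 41.3 | 21.2 |
| north | 40.0 | 44.1 | 23.1 |
| north-east | 3.00 | 12.0 | 5.2 |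
| north-east | 5.00 | 15.6 | 6.2 |
| north-east | 8.00 | 18.2 | 8.3 |
| north-east | 12.0 | 20.7 | 10.2 |
| north-east | 20.0 | 24.2 | 10.9 |
| north-east | 40.0 | 27.6 | 12.3 |

(standard deviation of a reading: 0.3 percentage points)

1. left-handed product and right-handed product together, in percent of the left-handed substrate and right-handed substrate charged together, at 30 h
2. excess of left-handed product over right-handed product in the product at 30 h
3. whether the exchange between left-handed substrate and right-handed substrate keeps pace with the reaction: how far the product's excess at 30 h gets from its value without exchange to its value with instant exchange (above 80 % keeps pace, below 20 % hardly takes part, else lags behind)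

- partner is single-handed; left-handed substrate and right-handed substrate are mirror images of each other, charged as a racemate, each of them at the stated concentration
- an excess is the difference of the two amounts in percent of their sum
- an excess is below zero if the other one leads
- the handed part of partner does not stay in what it makes, so the products of the two hands are mirror images too

We open the ledger with the north-east run. At 40.0 h in that run, 79.8 % of the partner charge stands in product. The last 20.0 h added 4.8 percentage points, against 17 points in the first 3.00 h, with 60.1 % of the substrate unused. We read this as partner being the limiting reagent, with the 20.2 % of it not in product at that reading taken, we suppose, by an exit we cannot see. In the north run at 40.0 h, product holds 33.6 % of the partner charge and the other 66.4 % is not in product, so at the same partner charge the north run, with less substrate, shows the smaller entry.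

We freeze the substrate at its mean level s, halfway between charge and remainder, and write the product's share as s/(s+h). The north run gives h = 0.656 M and the north-east run 0.405 M. These differ, so we take their geometric mean, 0.516 M, as the capture level: the mean substrate, both hands together, at which partner divides equally between product and exit.

For the flask we guess that 0.5 of the substrate turns, so s is 0.750 M and the share is 59.3 %. The north run had reached 93.0 % of its last reading by 30.0 h, so we expect 55.1 %. At a similar yield of 52.9 %, the north run shows a reading of 33.5 % for the excess, which we adopt. For the pace we have no reckoning.

The forecast gives 50 %, 35 % and "hardly takes part", and calls the falling excess “what no exchange predicts”.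

The flask gives 53.2 % and an excess of 34.5 %, and its exchange lags behind, getting 32 % of the way from the 30.3 % without exchange.

    partner + left-handed substrate → left-handed product (k = 4.30 × 10⁻⁵ L mol⁻¹ s⁻¹)
    partner + right-handed substrate → right-handed product (k = 1.70 × 10⁻⁵ L mol⁻¹ s⁻¹)
    partner ⇌ dormant form (K = 0.700, k = 4.70 × 10⁻⁵ s⁻¹)
    2 partner → homo dimer (k = 1.40 × 10⁻⁵ L mol⁻¹ s⁻¹)
    left-handed substrate ⇌ right-handed substrate (k = 6.70 × 10⁻⁶ s⁻¹)

In the flask at 30.0 h, product holds 60.0 % of the partner no longer free, so the flask's own capture level comes to 0.490 M, against the 0.516 M we carried. Partner's half-life by the forward step to dormant form alone, the way back not counted, is 4.1 h, shorter than its 9.0 h by reaction with left-handed substrate alone as charged.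

For the neighbour flask with 0.25 M of partner, we guess that 0.5 of its partner goes into product, so s is 0.938 M, and the frozen capture level gives a share of 64.5 % and a yield of 15.0 %. That flask gives 18.7 %.

The earlier runs and the new flask come from a simulation on assumed constants.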